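**Retrosynthetic overview**
1. Target 26 ⇐ C3–O tigloylation and C11–O Mitsunobu etherification with umbelliferone ⇐ silyl-protected 8,11-diol 22.
2. Ring B decoration of 22: C8 carbinol by MeLi addition to a C8 ketone; C11 by axial alkylation of the C8/C9 enolate (a temporary C6=C7 double bond blocks C7); the C8 ketone comes from an exocyclic methylidene.
3. Ring A decoration: the 4,4-dimethyl-3-ol comes from a 4-methyl-Δ4-3-ketone (11) by dissolving-metal reductive methylation (sets trans C5–H) and hydride reduction.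
4. Key disconnection: enone 11 (rings A and B) ⇐ monocyclic cyclobutanone 10. Ring A's only oxygenated carbon C3 is joined to the methyl-bearing quaternary fusion carbon C10 through C2–C1, so C3/C2/C1/C10 can be a 2,2-disubstituted cyclobutanone whose acyl–C(α) bond is C3–C10. The adjacent atoms C4 (carrying a methyl) and C5 (the other fusion atom) can be the two carbons of a 2-butynyl end tethered to C10 through C9–C8–C7–C6. Inserting C4≡C5 into C3–C10 enlarges the four-membered ring to ring A and closes ring B in the same step.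
5. Cyclobutanone 10 ⇐ decarboxylative asymmetric allylic alkylation (sets C10) ⇐ cyclobutanone + methallyl alcohol + 1-bromobut-2-yne. Ring order: four-membered ring (purchased), then rings A and B together in step 6; the coumarin is purchased.

Key step: step 6

Remark: positions are cited with decalin (drimane-type) locants: ring A = C1–C5 and C10, ring B = C5–C10, C11 = CH2O carbon on C9, C12 = carbon on C8. The (S)-configured PHOX ligand in step 5 is assumed to give (S)-10 by analogy with six-membered β-keto esters; if the sense proves opposite, the enantiomeric ligand is used.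

**Route**

Step 1
Reactants: 1 2-methylprop-2-en-1-ol; 2 1-bromobut-2-yne
Product: 4 2-methylidenehept-5-yn-1-ol, via dilithiated methallyl alcohol 3 (not isolated)
Conditions: n-BuLi (2.2 equiv), TMEDA, Et2O, 0 °C to rt; then 2, THF, −78 to 0 °C; H2O
Reagents that add atoms: none
Why: Double deprotonation (O–H and allylic C–H) gives a dianion whose allylic carbanion displaces the primary propargylic bromide (SN2 C-alkylation of an allyl anion); no stereocentre is formed.

Step 2
Reactants: 4 2-methylidenehept-5-yn-1-ol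
Product: 5 2-methylidenehept-5-yn-1-yl 1H-imidazole-1-carboxylate
Conditions: 1,1'-carbonyldiimidazole, CH2Cl2, 0 °C to rt
Reagents that add atoms: 1,1'-carbonyldiimidazole, O=C(n1ccnc1)n1ccnc1
Why: Acyl substitution at carbonyldiimidazole by the primary alcohol gives the activated imidazole-1-carboxylate with loss of one imidazole; no stereocentre.

Step 3
Reactants: 6 cyclobutanone; 5 2-methylidenehept-5-yn-1-yl 1H-imidazole-1-carboxylate
Product: 8 2-methylidenehept-5-yn-1-yl 2-oxocyclobutane-1-carboxylate (racemic), via lithium cyclobutenolate 7 (not isolated)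
Conditions: LiN(SiMe3)2, THF, −78 °C; then 5, BF3·OEt2, −78 °C; 1 M HCl
Reagents that add atoms: none
Why: Claisen-type C-acylation of the lithium enolate by the Lewis-acid-activated N-acylimidazole should give the β-keto ester, which is enolisable, so its configuration is irrelevant.

Step 4
Reactants: 8 2-methylidenehept-5-yn-1-yl 2-oxocyclobutane-1-carboxylate
Product: 9 2-methylidenehept-5-yn-1-yl 1-methyl-2-oxocyclobutane-1-carboxylate (racemic)
Conditions: MeI, K2CO3, acetone, rt
Reagents that add atoms: iodomethane, CI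
Why: SN2 C-alkylation of the stabilised β-keto ester enolate installs the future C10 methyl as a racemic quaternary centre.

Step 5
Reactants: 9 2-methylidenehept-5-yn-1-yl 1-methyl-2-oxocyclobutane-1-carboxylate
Product: 10 (S)-2-methyl-2-(2-methylidenehept-5-yn-1-yl)cyclobutan-1-one
Conditions: Pd2(dba)3 (2.5 mol %), (S)-(CF3)3-t-BuPHOX (6 mol %), toluene, 25 °C
Reagents that add atoms: none
Why: Decarboxylative asymmetric allylic alkylation (Tsuji–Trost type): ionisation of the 2-substituted allyl ester by zerovalent palladium and loss of CO2 give a prochiral enolate/π-allyl pair, so both enantiomers of 9 converge and the chiral P,N ligand decides which enolate face is allylated, setting C10 as (S).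

Step 6
Reactants: 10 (S)-2-methyl-2-(2-methylidenehept-5-yn-1-yl)cyclobutan-1-one
Product: 11 (S)-1,4a-dimethyl-6-methylidene-4,4a,5,6,7,8-hexahydronaphthalen-2(3H)-one
Conditions: [Rh(cod)Cl]2 (5 mol %), PMe2Ph (20 mol %), 1,4-dioxane, 130 °C, sealed tube
Reagents that add atoms: none
Why: Monovalent rhodium adds oxidatively into the strained acyl–C(α) bond C3–C10 to give a five-membered acyl rhodacycle (trivalent rhodium), the tethered alkyne inserts syn into the Rh–C10 bond, and C(acyl)–C(vinyl) reductive elimination closes the enone, so that C4≡C5 is inserted into C3–C10 and the four-membered ring becomes ring A. The closest known reaction type is the rhodium-catalysed intramolecular carboacylation ("cut-and-sew", formal [4+2]) of cyclobutanones that carry an alkyne tether on the α-carbon, which gives fused cyclohexenones. Ring B closes by 6-exo-dig carbometalation (C10–C5 bond) and ring A by reductive elimination from the resulting seven-membered rhodacycle (C3–C4 bond), a two-atom ring enlargement. No stereocentre is created, and C10 is carried through with retention because the C10–Rh bond is formed and consumed stereoretentively. The step needs cleavage of the hindered C3–C10 bond rather than C3–C2: insertion into either bond is reversible, but only the C10-bound metallacycle can reach the alkyne, so the product should form by Curtin–Hammett selection, while the small electron-rich phosphine disfavours decarbonylation. The 1,1-disubstituted olefin sits one carbon from C10 and could insert only by forming a three- or four-membered ring, so it should stay a spectator.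

Step 7
Reactants: 11 (S)-1,4a-dimethyl-6-methylidene-4,4a,5,6,7,8-hexahydronaphthalen-2(3H)-one
Product: 13 (4aS,8aS)-1,1,4a-trimethyl-6-methylideneoctahydronaphthalen-2(1H)-one, via lithium enolate 12 (not isolated)
Conditions: Li (2.2 equiv), NH3(l), THF, t-BuOH (1 equiv), −78 °C; evaporate NH3; MeI, THF, −78 to 0 °C; H2O
Reagents that add atoms: iodomethane, CI
Why: Dissolving-metal reductive alkylation (Birch type): the β-carbanion at C5 is protonated axially to give the trans-decalin (C5 (S), H anti to the C10 methyl), and the regiospecific C3/C4 lithium enolate is C-methylated to build the gem-dimethyl group.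

Step 8
Reactants: 13 (4aS,8aS)-1,1,4a-trimethyl-6-methylideneoctahydronaphthalen-2(1H)-one
Product: 14 (2R,4aS,8aS)-1,1,4a-trimethyl-6-methylidenedecahydronaphthalen-2-ol
Conditions: NaBH4, MeOH, 0 °C
Reagents that add atoms: none
Why: Hydride reduction with axial delivery to the C3 ketone, on the face away from the axial C4 methyl, should give the equatorial alcohol (C3 (R), OH cis to the C10 methyl).

Step 9
Reactants: 14 (2R,4aS,8aS)-1,1,4a-trimethyl-6-methylidenedecahydronaphthalen-2-ol
Product: 15 tert-butyldimethyl{[(2R,4aS,8aS)-1,1,4a-trimethyl-6-methylidenedecahydronaphthalen-2-yl]oxy}silane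
Conditions: TBSOTf, 2,6-lutidine, CH2Cl2, 0 °C to rt
Reagents that add atoms: tert-butyldimethylsilyl trifluoromethanesulfonate, CC(C)(C)[Si](C)(C)OS(=O)(=O)C(F)(F)F
Why: O-Silylation of the hindered secondary alcohol with the silyl triflate protects C3–OH through the base and organolithium steps; no stereocentre changes.

Step 10
Reactants: 15 tert-butyldimethyl{[(2R,4aS,8aS)-1,1,4a-trimethyl-6-methylidenedecahydronaphthalen-2-yl]oxy}silane
Product: 17 (4aS,6R,8aS)-6-[(tert-butyldimethylsilyl)oxy]-5,5,8a-trimethyloctahydronaphthalen-2(1H)-one, via ozonide 16 (not isolated)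
Conditions: O3, CH2Cl2, −78 °C; then Me2S, −78 °C to rt
Reagents that add atoms: ozone, [O-][O+]=O
Why: Ozonolysis of the 1,1-disubstituted olefin (1,3-dipolar cycloaddition, cycloreversion, reductive work-up) unveils the C8 ketone without touching the silyl ether or any stereocentre.

Step 11
Reactants: 17 (4aS,6R,8aS)-6-[(tert-butyldimethylsilyl)oxy]-5,5,8a-trimethyloctahydronaphthalen-2(1H)-one
Product: 18 (4aS,6R,8aS)-6-[(tert-butyldimethylsilyl)oxy]-5,5,8a-trimethyl-4a,5,6,7,8,8a-hexahydronaphthalen-2(1H)-one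
Conditions: IBX, DMSO, 70 °C
Reagents that add atoms: none
Why: IBX-mediated α,β-dehydrogenation can only run toward C7–C6 because C10 is quaternary, which makes C7 sp2 and leaves C9 as the only enolisable position.

Step 12
Reactants: 18 (4aS,6R,8aS)-6-[(tert-butyldimethylsilyl)oxy]-5,5,8a-trimethyl-4a,5,6,7,8,8a-hexahydronaphthalen-2(1H)-one
Product: 20 (1S,4aS,6R,8aR)-1-[(benzyloxy)methyl]-6-[(tert-butyldimethylsilyl)oxy]-5,5,8a-trimethyl-4a,5,6,7,8,8a-hexahydronaphthalen-2(1H)-one, via lithium dienolate 19 (not isolated)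
Conditions: LiN(i-Pr)2, THF, −78 °C; then BnOCH2Cl, −78 to −40 °C
Reagents that add atoms: benzyl chloromethyl ether, ClCOCc1ccccc1
Why: Kinetic α′-deprotonation gives the cross-conjugated C8–C9 enolate, which is alkylated (SN2) along the axial trajectory on the face opposite the C10 methyl, setting C9 (S) with the CH2O group trans to that methyl.

Step 13
Reactants: 20 (1S,4aS,6R,8aR)-1-[(benzyloxy)methyl]-6-[(tert-butyldimethylsilyl)oxy]-5,5,8a-trimethyl-4a,5,6,7,8,8a-hexahydronaphthalen-2(1H)-one
Product: 21 (1S,2R,4aS,6R,8aR)-1-[(benzyloxy)methyl]-6-[(tert-butyldimethylsilyl)oxy]-2,5,5,8a-tetramethyl-1,2,4a,5,6,7,8,8a-octahydronaphthalen-2-ol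
Conditions: MeLi, CeCl3, THF, −78 °C
Reagents that add atoms: methyllithium, [Li]C
Why: 1,2-Addition of the weakly basic organocerium reagent to the enone carbonyl: the C10 methyl is syn-axial to one face of C8, so the methyl should enter anti to it and give the C8 (R) tertiary alcohol with OH cis to the C10 methyl.

Step 14
Reactants: 21 (1S,2R,4aS,6R,8aR)-1-[(benzyloxy)methyl]-6-[(tert-butyldimethylsilyl)oxy]-2,5,5,8a-tetramethyl-1,2,4a,5,6,7,8,8a-octahydronaphthalen-2-ol
Product: 22 (1S,2R,4aS,6R,8aR)-6-[(tert-butyldimethylsilyl)oxy]-1-(hydroxymethyl)-2,5,5,8a-tetramethyldecahydronaphthalen-2-ol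
Conditions: H2 (1 atm), Pd/C, NaHCO3, EtOAc–EtOH, rt
Reagents that add atoms: none
Why: Heterogeneous catalytic hydrogenation saturates the C6–C7 olefin and hydrogenolyses the benzyl ether in one operation; no stereocentre is created and the buffer protects the tertiary allylic alcohol from ionisation.

Step 15
Reactants: 22 (1S,2R,4aS,6R,8aR)-6-[(tert-butyldimethylsilyl)oxy]-1-(hydroxymethyl)-2,5,5,8a-tetramethyldecahydronaphthalen-2-ol; 23 7-hydroxy-2H-chromen-2-one (umbelliferone)
Product: 24 7-{[(1S,2R,4aS,6R,8aR)-6-[(tert-butyldimethylsilyl)oxy]-2-hydroxy-2,5,5,8a-tetramethyldecahydronaphthalen-1-yl]methoxy}-2H-chromen-2-one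
Conditions: PPh3, DIAD, THF, 0 °C to 40 °C
Reagents that add atoms: none
Why: Mitsunobu etherification: the primary C11 alcohol is activated as an alkoxyphosphonium ion and displaced by the acidic phenol, while the tertiary C8 alcohol (anti to C11, unable to cyclise) does not react; no stereocentre is involved.

Step 16
Reactants: 24 7-{[(1S,2R,4aS,6R,8aR)-6-[(tert-butyldimethylsilyl)oxy]-2-hydroxy-2,5,5,8a-tetramethyldecahydronaphthalen-1-yl]methoxy}-2H-chromen-2-one
Product: 25 7-{[(1S,2R,4aS,6R,8aR)-2,6-dihydroxy-2,5,5,8a-tetramethyldecahydronaphthalen-1-yl]methoxy}-2H-chromen-2-one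
Conditions: HF·pyridine, THF, 0 °C to rt
Reagents that add atoms: none
Why: Fluoride-induced Si–O cleavage frees the C3 alcohol under buffered conditions that should leave the lactone, the aryl ether and the tertiary alcohol intact.

Step 17
Reactants: 25 7-{[(1S,2R,4aS,6R,8aR)-2,6-dihydroxy-2,5,5,8a-tetramethyldecahydronaphthalen-1-yl]methoxy}-2H-chromen-2-one
Product: 26 (2R,4aR,5S,6R,8aS)-6-hydroxy-1,1,4a,6-tetramethyl-5-{[(2-oxo-2H-chromen-7-yl)oxy]methyl}decahydronaphthalen-2-yl (2E)-2-methylbut-2-enoate
Conditions: (E)-2-methylbut-2-enoyl chloride, Et3N, DMAP (cat.), CH2Cl2, 0 °C to rt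
Reagents that add atoms: (E)-2-methylbut-2-enoyl chloride, C/C=C(\C)C(Cl)=O
Why: DMAP-catalysed acylation (nucleophilic catalysis) esterifies the secondary C3 alcohol, the tertiary C8 alcohol being too hindered to react, and the (E)-geometry of the tigloyl group is retained.

**Compound list**
1 | 2-methylprop-2-en-1-ol | C=C(C)CO | starting material
2 | 1-bromobut-2-yne | CC#CCBr | starting material
3 | dilithiated methallyl alcohol (lithium 2-(lithiomethyl)prop-2-en-1-olate) | [Li]CC(=C)CO[Li] | intermediate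
4 | 2-methylidenehept-5-yn-1-ol | C=C(CO)CCC#CC | intermediate
5 | 2-methylidenehept-5-yn-1-yl 1H-imidazole-1-carboxylate | C=C(COC(=O)n1ccnc1)CCC#CC | intermediate
6 | cyclobutanone | O=C1CCC1 | starting material
7 | lithium cyclobut-1-en-1-olate | [Li]OC1=CCC1 | intermediate
8 | 2-methylidenehept-5-yn-1-yl 2-oxocyclobutane-1-carboxylate (racemic) | O=C1CCC1C(=O)OCC(=C)CCC#CC | intermediate
9 | 2-methylidenehept-5-yn-1-yl 1-methyl-2-oxocyclobutane-1-carboxylate (racemic) | CC1(CCC1=O)C(=O)OCC(=C)CCC#CC | intermediate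
10 | (S)-2-methyl-2-(2-methylidenehept-5-yn-1-yl)cyclobutan-1-one | O=C1CC[C@@]1(C)CC(=C)CCC#CC | intermediate
11 | (S)-1,4a-dimethyl-6-methylidene-4,4a,5,6,7,8-hexahydronaphthalen-2(3H)-one | O=C1CC[C@]2(C)C(CCC(=C)C2)=C1C | intermediate
12 | lithium (4aS,8aS)-1,4a-dimethyl-6-methylidene-3,4,4a,5,6,7,8,8a-octahydronaphthalen-2-olate | [Li]OC=1CC[C@]2(C)[C@H](CCC(=C)C2)C=1C | intermediate
13 | (4aS,8aS)-1,1,4a-trimethyl-6-methylideneoctahydronaphthalen-2(1H)-one | O=C1CC[C@]2(C)[C@H](CCC(=C)C2)C1(C)C | intermediate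
14 | (2R,4aS,8aS)-1,1,4a-trimethyl-6-methylidenedecahydronaphthalen-2-ol | O[C@@H]1CC[C@]2(C)[C@H](CCC(=C)C2)C1(C)C | intermediate
15 | tert-butyldimethyl{[(2R,4aS,8aS)-1,1,4a-trimethyl-6-methylidenedecahydronaphthalen-2-yl]oxy}silane | CC(C)(C)[Si](C)(C)O[C@@H]1CC[C@]2(C)[C@H](CCC(=C)C2)C1(C)C | intermediate
16 | secondary ozonide of 15 (spiro-1,2,4-trioxolane at C8, mixture at the spiro carbon) | CC(C)(C)[Si](C)(C)O[C@@H]1CC[C@]2(C)[C@H](CCC3(OCOO3)C2)C1(C)C | intermediate
17 | (4aS,6R,8aS)-6-[(tert-butyldimethylsilyl)oxy]-5,5,8a-trimethyloctahydronaphthalen-2(1H)-one | CC(C)(C)[Si](C)(C)O[C@@H]1CC[C@]2(C)[C@H](CCC(=O)C2)C1(C)C | intermediate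
18 | (4aS,6R,8aS)-6-[(tert-butyldimethylsilyl)oxy]-5,5,8a-trimethyl-4a,5,6,7,8,8a-hexahydronaphthalen-2(1H)-one | CC(C)(C)[Si](C)(C)O[C@@H]1CC[C@]2(C)[C@H](C=CC(=O)C2)C1(C)C | intermediate
19 | lithium cross-conjugated dienolate of 18 (O–Li on C8; C8=C9 and C6=C7) | CC(C)(C)[Si](C)(C)O[C@@H]1CC[C@]2(C)[C@H](C=CC(O[Li])=C2)C1(C)C | intermediate
20 | (1S,4aS,6R,8aR)-1-[(benzyloxy)methyl]-6-[(tert-butyldimethylsilyl)oxy]-5,5,8a-trimethyl-4a,5,6,7,8,8a-hexahydronaphthalen-2(1H)-one | CC(C)(C)[Si](C)(C)O[C@@H]1CC[C@]2(C)[C@H](C=CC(=O)[C@@H]2COCc2ccccc2)C1(C)C | intermediate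
21 | (1S,2R,4aS,6R,8aR)-1-[(benzyloxy)methyl]-6-[(tert-butyldimethylsilyl)oxy]-2,5,5,8a-tetramethyl-1,2,4a,5,6,7,8,8a-octahydronaphthalen-2-ol | CC(C)(C)[Si](C)(C)O[C@@H]1CC[C@]2(C)[C@H](C=C[C@@](C)(O)[C@@H]2COCc2ccccc2)C1(C)C | intermediate
22 | (1S,2R,4aS,6R,8aR)-6-[(tert-butyldimethylsilyl)oxy]-1-(hydroxymethyl)-2,5,5,8a-tetramethyldecahydronaphthalen-2-ol | CC(C)(C)[Si](C)(C)O[C@@H]1CC[C@]2(C)[C@H](CC[C@@](C)(O)[C@@H]2CO)C1(C)C | intermediate
23 | 7-hydroxy-2H-chromen-2-one (umbelliferone) | O=c1ccc2ccc(O)cc2o1 | starting material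
24 | 7-{[(1S,2R,4aS,6R,8aR)-6-[(tert-butyldimethylsilyl)oxy]-2-hydroxy-2,5,5,8a-tetramethyldecahydronaphthalen-1-yl]methoxy}-2H-chromen-2-one | CC(C)(C)[Si](C)(C)O[C@@H]1CC[C@]2(C)[C@H](CC[C@@](C)(O)[C@@H]2COc2ccc3ccc(=O)oc3c2)C1(C)C | intermediate
25 | 7-{[(1S,2R,4aS,6R,8aR)-2,6-dihydroxy-2,5,5,8a-tetramethyldecahydronaphthalen-1-yl]methoxy}-2H-chromen-2-one | O[C@@H]1CC[C@]2(C)[C@H](CC[C@@](C)(O)[C@@H]2COc2ccc3ccc(=O)oc3c2)C1(C)C | intermediate
26 | (2R,4aR,5S,6R,8aS)-6-hydroxy-1,1,4a,6-tetramethyl-5-{[(2-oxo-2H-chromen-7-yl)oxy]methyl}decahydronaphthalen-2-yl (2E)-2-methylbut-2-enoate | C/C=C(\C)C(=O)O[C@@H]1CC[C@]2(C)[C@H](CC[C@@](C)(O)[C@@H]2COc2ccc3ccc(=O)oc3c2)C1(C)C | target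

**Step count and risks**
Total steps: 17. Longest linear sequence: 17 steps (1 to 26).

Most likely to fail:

1. Step 6. The catalyst may be diverted before C–C insertion: isomerisation of the 1,1-disubstituted olefin, cycloisomerisation of the 1,5-enyne, or decarbonylation of the acyl-rhodium intermediate. The fallback sets out from 10 and returns at 17; it takes the olefin out before the ring enlargement and carries C8 at the ketone level. Ozonolysis of 10 (O3, CH2Cl2, −78 °C; Me2S) should give (S)-2-methyl-2-(2-oxohept-5-yn-1-yl)cyclobutan-1-one F1. The same rhodium-catalysed alkyne insertion on F1 should give the enedione (S)-1,4a-dimethyl-4,4a,7,8-tetrahydronaphthalene-2,6(3H,5H)-dione F2. Ethylene glycol and TsOH (benzene, reflux) should ketalise only the saturated C8 ketone to the dioxolane enone F3. Reductive methylation as in step 7 gives the trans-decalone ketal F4, NaBH4 the equatorial alcohol F5, and TBSOTf/2,6-lutidine the silyl ether F6. PPTS in wet acetone then releases the C8 ketone, which is 17.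

2. Step 13. Facial selectivity at C8 may be poor or reversed, because the axial C11 substituent on C9 hinders the face from which the methyl must enter. The fallback sets out from 20 and returns at 22; it reverses the polarity so that oxygen, not carbon, is delivered from the face opposite the C9 substituent. Selective hydrogenation of the C6–C7 olefin (H2, Pd/C, Ph2S, EtOAc) gives the saturated benzyloxymethyl ketone F7. Wittig methylenation (Ph3P=CH2, THF) gives the C8 methylidene compound F8. Epoxidation (mCPBA, NaHCO3, CH2Cl2) from the face anti to the axial CH2OBn gives the spiro-oxirane with the C8–O bond cis to the C10 methyl F9. LiAlH4 opens it at the primary carbon to the tertiary alcohol benzyl ether F10, and hydrogenolysis (H2, Pd/C) gives 22.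

3. Step 15. SN2 displacement at the β,β-branched (neopentyl-like) C11 carbon may be too slow, so that elimination of the activated alcohol or alkylation of the hydrazide competes. The fallback sets out from 22 and returns at 24; it forms the ether from the aryl side. Palladium-catalysed C–O cross-coupling of the primary alcohol of 22 with 7-bromo-2H-chromen-2-one (Pd2(dba)3, t-BuBrettPhos, Cs2CO3, toluene, 80 °C) should give 24 directly, with the tertiary alcohol unreactive. No new intermediate is made.

Further compounds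
F1 | step 6 | (S)-2-methyl-2-(2-oxohept-5-yn-1-yl)cyclobutan-1-one | O=C1CC[C@@]1(C)CC(=O)CCC#CC
F2 | step 6 | (S)-1,4a-dimethyl-4,4a,7,8-tetrahydronaphthalene-2,6(3H,5H)-dione | O=C1CC[C@]2(C)C(CCC(=O)C2)=C1C
F3 | step 6 | C8 ethylene ketal (1,3-dioxolane) of F2, enone retained, C10 (S) | O=C1CC[C@]2(C)C(CCC3(OCCO3)C2)=C1C
F4 | step 6 | C8 ethylene ketal of the trans-fused 4,4,10-trimethyl-3-ketone, C5 (S), C10 (S) | O=C1CC[C@]2(C)[C@H](CCC3(OCCO3)C2)C1(C)C
F5 | step 6 | C8 ethylene ketal of the equatorial 3-alcohol, C3 (R), C5 (S), C10 (S) | O[C@@H]1CC[C@]2(C)[C@H](CCC3(OCCO3)C2)C1(C)C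
F6 | step 6 | tert-butyldimethylsilyl ether of F5 | CC(C)(C)[Si](C)(C)O[C@@H]1CC[C@]2(C)[C@H](CCC3(OCCO3)C2)C1(C)C
F7 | step 13 | (1S,4aS,6R,8aR)-1-[(benzyloxy)methyl]-6-[(tert-butyldimethylsilyl)oxy]-5,5,8a-trimethyloctahydronaphthalen-2(1H)-one | CC(C)(C)[Si](C)(C)O[C@@H]1CC[C@]2(C)[C@H](CCC(=O)[C@@H]2COCc2ccccc2)C1(C)C
F8 | step 13 | C8 methylidene analogue of F7 (C8=CH2 in place of C8=O) | CC(C)(C)[Si](C)(C)O[C@@H]1CC[C@]2(C)[C@H](CCC(=C)[C@@H]2COCc2ccccc2)C1(C)C
F9 | step 13 | C8 spiro-oxirane of F8 with the C8–O bond cis to the C10 methyl | CC(C)(C)[Si](C)(C)O[C@@H]1CC[C@]2(C)[C@H](CC[C@@]3(OC3)[C@@H]2COCc2ccccc2)C1(C)C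
F10 | step 13 | (1S,2R,4aS,6R,8aR)-1-[(benzyloxy)methyl]-6-[(tert-butyldimethylsilyl)oxy]-2,5,5,8a-tetramethyldecahydronaphthalen-2-ol | CC(C)(C)[Si](C)(C)O[C@@H]1CC[C@]2(C)[C@H](CC[C@@](C)(O)[C@@H]2COCc2ccccc2)C1(C)C
F0 | step 15 | none | none
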